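**Retrosynthetic overview**
- The strategy rests on the syn (threo, 7R,8R) pair C7/C8: C7 is the benzylic carbinol carbon on ring A (3,4,5-trimethoxyphenyl), C8 carries the ether oxygen to ring B, and only the one-carbon CH2OH arm C9 lies beyond C8.
- Last disconnection: the allyl group at C4' of ring B, added by C–H borylation at the only aromatic C–H with no ortho substituent and then palladium-catalysed allylation; ring B therefore travels as plain 2,6-dimethoxyphenyl through the organolithium and alkene-cleavage steps.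
- C9–OH comes from a vinyl group by dihydroxylation, periodate cleavage and borohydride reduction.
- Key disconnection C7–C8: a (Z)-γ-(2,6-dimethoxyphenoxy)allyl pinacol boronate adds to 3,4,5-trimethoxybenzaldehyde under a chiral phosphoric acid and sets both stereocentres; the boronate comes from the allyl ether of 2,6-dimethoxyphenol by lithiation and borylation.
- No ring is formed at any stage; ring A and ring B are both bought.

Key step: step 3

Assumption: the facial preference of 3,3'-bis(2,4,6-triisopropylphenyl)-1,1'-binaphthyl-2,2'-diyl hydrogen phosphate in allylboration of aryl aldehydes (the (R)-acid sends the allyl unit to the Re face) is taken to hold for the γ-aryloxy reagent, so the (S)-acid is specified for Si-face attack and 7R; locants C7, C8, C9 follow neolignan numbering.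

**Route**

Step 1
Reactants: 1 2,6-dimethoxyphenol; 2 allyl bromide
Product: 3 2-(allyloxy)-1,3-dimethoxybenzene
Conditions: K2CO3, acetone, reflux
Reagents that add atoms: none
Why: Williamson O-allylation of the phenoxide, run well below the temperature at which the doubly ortho-blocked ether would undergo para-Claisen rearrangement.

Step 2
Reactants: 3 2-(allyloxy)-1,3-dimethoxybenzene; 4 2-isopropoxy-4,4,5,5-tetramethyl-1,3,2-dioxaborolane
Product: 7 (Z)-2-[3-(2,6-dimethoxyphenoxy)prop-2-en-1-yl]-4,4,5,5-tetramethyl-1,3,2-dioxaborolane, via (Z)-aryloxyallyllithium 5 (not isolated), via lithium isopropoxyborate complex 6 (not isolated)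
Conditions: sec-BuLi (1.1 equiv), THF, −78 °C; 4, −78 °C; sat. aq. NH4Cl, −78 °C to rt; used promptly after filtration through deactivated silica
Reagents that add atoms: none
Why: Allylic deprotonation alpha to the ether oxygen (faster at −78 °C than ring metalation beside a methoxy group) gives the 1-aryloxyallyl anion in its oxygen-chelated cis form, and borate electrophiles are taken up at the remote γ-carbon, which is the standard metalation–borylation preparation of (Z)-γ-alkoxyallylboronates, so protonolysis of the ate complex should leave the Z enol ether boronate.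

Step 3
Reactants: 7 (Z)-2-[3-(2,6-dimethoxyphenoxy)prop-2-en-1-yl]-4,4,5,5-tetramethyl-1,3,2-dioxaborolane (1.3 equiv); 8 3,4,5-trimethoxybenzaldehyde
Product: 10 (1R,2R)-2-(2,6-dimethoxyphenoxy)-1-(3,4,5-trimethoxyphenyl)but-3-en-1-ol, via pinacol borate ester 9 (not isolated)
Conditions: (S)-3,3'-bis(2,4,6-triisopropylphenyl)-1,1'-binaphthyl-2,2'-diyl hydrogen phosphate (5 mol%), 4 Å molecular sieves, toluene, −30 °C; aq. NaHCO3 work-up
Reagents that add atoms: none
Why: The acid-catalysed allylboration runs through a closed six-membered chair (Zimmerman–Traxler type) transition state in which boron binds the aldehyde oxygen and the γ-carbon of 7 attacks the carbonyl carbon with allylic transposition, so the C7–C8 bond forms, the boron-bearing CH2 becomes the terminal vinyl carbon and no ring is closed. The closest known reactions are the chiral phosphoric acid catalysed addition of (Z)-γ-alkoxyallyl pinacol boronates to aldehydes and the Brown (Z)-γ-alkoxyallylboration, both of which give syn 1,2-diol monoethers. C8 is set relative to C7 by the Z enol ether geometry, which forces the aryloxy group axial while the aldehyde aryl group sits equatorial and so gives the syn (threo) pair. C7 is set by the catalyst, whose P–OH hydrogen-bonds to a boronate oxygen while P=O contacts the formyl hydrogen, so that the (S)-acid should expose the Si face of 8 and give 7R, hence (1R,2R). The step needs γ- over α-attack, retention of the Z geometry and a slow uncatalysed background: the closed transition state secures the first, the weakly basic aryl enol ether should not isomerise under the dry weak acid, and the electron-rich aldehyde 8 reacts only sluggishly with a pinacol boronate at −30 °C without the acid.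

Step 4
Reactants: 10 (1R,2R)-2-(2,6-dimethoxyphenoxy)-1-(3,4,5-trimethoxyphenyl)but-3-en-1-ol
Product: 13 (1R,2R)-2-(2,6-dimethoxyphenoxy)-1-(3,4,5-trimethoxyphenyl)propane-1,3-diol, via butane-1,3,4-triol 11 (not isolated), via alpha-aryloxy aldehyde 12 (not isolated)
Conditions: OsO4 (2 mol%), N-methylmorpholine N-oxide, acetone/H2O, rt; NaIO4, rt; extraction; NaBH4, MeOH, 0 °C
Reagents that add atoms: osmium tetroxide O=[Os](=O)(=O)=O; N-methylmorpholine N-oxide C[N+]1([O-])CCOCC1
Why: Upjohn dihydroxylation of the only alkene, Malaprade cleavage of the new terminal 1,2-diol (the C7 hydroxyl has no vicinal hydroxyl partner) and immediate borohydride reduction give the C9 alcohol without touching C7 or C8; osmium and periodate are used because ozone would also attack the two electron-rich polymethoxyarenes, and the aldehyde is reduced at once so that C8 is not epimerised and retro-aldol cleavage does not set in.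

Step 5
Reactants: 13 (1R,2R)-2-(2,6-dimethoxyphenoxy)-1-(3,4,5-trimethoxyphenyl)propane-1,3-diol
Product: 14 (1R,2R)-1,3-bis(tert-butyldimethylsilyloxy)-2-(2,6-dimethoxyphenoxy)-1-(3,4,5-trimethoxyphenyl)propane
Conditions: t-BuMe2SiOTf (2.5 equiv), 2,6-lutidine, CH2Cl2, −78 to 0 °C
Reagents that add atoms: tert-butyldimethylsilyl trifluoromethanesulfonate CC(C)(C)[Si](C)(C)OS(=O)(=O)C(F)(F)F
Why: Silyl triflate silylation under lutidine buffering caps the primary and the hindered benzylic hydroxyl, whose O–H bonds would otherwise consume the boron reagent of the next step, with groups that are later removed by fluoride without acid.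

Step 6
Reactants: 14 (1R,2R)-1,3-bis(tert-butyldimethylsilyloxy)-2-(2,6-dimethoxyphenoxy)-1-(3,4,5-trimethoxyphenyl)propane
Product: 15 (1R,2R)-1,3-bis(tert-butyldimethylsilyloxy)-2-[2,6-dimethoxy-4-(4,4,5,5-tetramethyl-1,3,2-dioxaborolan-2-yl)phenoxy]-1-(3,4,5-trimethoxyphenyl)propane
Conditions: [Ir(OMe)(cod)]2 (1.5 mol%), 4,4'-di-tert-butyl-2,2'-bipyridine (3 mol%), B2pin2 (1.0 equiv), THF, 80 °C
Reagents that add atoms: bis(pinacolato)diboron CC1(C)OB(OC1(C)C)B1OC(C)(C)C(C)(C)O1
Why: Iridium-catalysed aromatic C–H borylation (Ishiyama–Miyaura–Hartwig) is governed by sterics, and C4' of ring B, para to the ether oxygen and flanked by two C–H positions, is the only aromatic C–H of 14 without an ortho substituent (each ring A hydrogen lies between a methoxy group and the branched side chain), so a single aryl boronate should form while silyl and methyl ethers stay inert.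

Step 7
Reactants: 15 (1R,2R)-1,3-bis(tert-butyldimethylsilyloxy)-2-[2,6-dimethoxy-4-(4,4,5,5-tetramethyl-1,3,2-dioxaborolan-2-yl)phenoxy]-1-(3,4,5-trimethoxyphenyl)propane; 2 allyl bromide
Product: 16 (1R,2R)-2-(4-allyl-2,6-dimethoxyphenoxy)-1,3-bis(tert-butyldimethylsilyloxy)-1-(3,4,5-trimethoxyphenyl)propane
Conditions: Pd(PPh3)4 (5 mol%), K2CO3, THF/H2O, 65 °C
Reagents that add atoms: none
Why: Suzuki–Miyaura allyl–aryl coupling, in which allyl bromide adds oxidatively to zerovalent palladium, the base-activated aryl boronate transmetalates to the π-allylpalladium bromide and reductive elimination forms the aryl–CH2 bond; the unsubstituted allyl unit has no regiochemical ambiguity and the mild base and temperature should keep the double bond out of conjugation.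

Step 8
Reactants: 16 (1R,2R)-2-(4-allyl-2,6-dimethoxyphenoxy)-1,3-bis(tert-butyldimethylsilyloxy)-1-(3,4,5-trimethoxyphenyl)propane
Product: 17 (1R,2R)-2-(4-allyl-2,6-dimethoxyphenoxy)-1-(3,4,5-trimethoxyphenyl)propane-1,3-diol (target, 7R,8R)
Conditions: Bu4NF (3 equiv), THF, 0 °C to rt
Reagents that add atoms: none
Why: Fluoride-induced silyl ether cleavage frees both hydroxyls under non-acidic conditions, so the electron-rich benzylic C7 carbinol cannot ionise and epimerise and the allyl group is untouched.

**Compound list**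
1 | 2,6-dimethoxyphenol | COc1cccc(OC)c1O | starting material
2 | allyl bromide | C=CCBr | starting material
3 | 2-(allyloxy)-1,3-dimethoxybenzene | C=CCOc1c(OC)cccc1OC | intermediate
4 | 2-isopropoxy-4,4,5,5-tetramethyl-1,3,2-dioxaborolane | CC(C)OB1OC(C)(C)C(C)(C)O1 | starting material
5 | (Z)-[3-(2,6-dimethoxyphenoxy)allyl]lithium (delocalised 1-aryloxyallyl anion, lithium held by the ether oxygen; drawn as the γ-lithio form) | COc1cccc(OC)c1O/C=C\C[Li] | intermediate
6 | lithium [(Z)-3-(2,6-dimethoxyphenoxy)allyl](isopropoxy)(pinacolato)borate | [Li+].COc1cccc(OC)c1O/C=C\C[B-]1(OC(C)C)OC(C)(C)C(C)(C)O1 | intermediate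
7 | (Z)-2-[3-(2,6-dimethoxyphenoxy)prop-2-en-1-yl]-4,4,5,5-tetramethyl-1,3,2-dioxaborolane | COc1cccc(OC)c1O/C=C\CB1OC(C)(C)C(C)(C)O1 | intermediate
8 | 3,4,5-trimethoxybenzaldehyde | COc1cc(C=O)cc(OC)c1OC | starting material
9 | 2-{[(1R,2R)-2-(2,6-dimethoxyphenoxy)-1-(3,4,5-trimethoxyphenyl)but-3-en-1-yl]oxy}-4,4,5,5-tetramethyl-1,3,2-dioxaborolane | COc1cccc(OC)c1O[C@H](C=C)[C@H](OB1OC(C)(C)C(C)(C)O1)c1cc(OC)c(OC)c(OC)c1 | intermediate
10 | (1R,2R)-2-(2,6-dimethoxyphenoxy)-1-(3,4,5-trimethoxyphenyl)but-3-en-1-ol | COc1cccc(OC)c1O[C@H](C=C)[C@H](O)c1cc(OC)c(OC)c(OC)c1 | intermediate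
11 | (1R,2S)-2-(2,6-dimethoxyphenoxy)-1-(3,4,5-trimethoxyphenyl)butane-1,3,4-triol (both C3 epimers) | COc1cccc(OC)c1O[C@H](C(O)CO)[C@H](O)c1cc(OC)c(OC)c(OC)c1 | intermediate
12 | (2S,3R)-2-(2,6-dimethoxyphenoxy)-3-hydroxy-3-(3,4,5-trimethoxyphenyl)propanal | COc1cccc(OC)c1O[C@H](C=O)[C@H](O)c1cc(OC)c(OC)c(OC)c1 | intermediate
13 | (1R,2R)-2-(2,6-dimethoxyphenoxy)-1-(3,4,5-trimethoxyphenyl)propane-1,3-diol | COc1cccc(OC)c1O[C@H](CO)[C@H](O)c1cc(OC)c(OC)c(OC)c1 | intermediate
14 | (1R,2R)-1,3-bis(tert-butyldimethylsilyloxy)-2-(2,6-dimethoxyphenoxy)-1-(3,4,5-trimethoxyphenyl)propane | COc1cccc(OC)c1O[C@H](CO[Si](C)(C)C(C)(C)C)[C@H](O[Si](C)(C)C(C)(C)C)c1cc(OC)c(OC)c(OC)c1 | intermediate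
15 | (1R,2R)-1,3-bis(tert-butyldimethylsilyloxy)-2-[2,6-dimethoxy-4-(4,4,5,5-tetramethyl-1,3,2-dioxaborolan-2-yl)phenoxy]-1-(3,4,5-trimethoxyphenyl)propane | COc1cc(B2OC(C)(C)C(C)(C)O2)cc(OC)c1O[C@H](CO[Si](C)(C)C(C)(C)C)[C@H](O[Si](C)(C)C(C)(C)C)c1cc(OC)c(OC)c(OC)c1 | intermediate
16 | (1R,2R)-2-(4-allyl-2,6-dimethoxyphenoxy)-1,3-bis(tert-butyldimethylsilyloxy)-1-(3,4,5-trimethoxyphenyl)propane | C=CCc1cc(OC)c(O[C@H](CO[Si](C)(C)C(C)(C)C)[C@H](O[Si](C)(C)C(C)(C)C)c2cc(OC)c(OC)c(OC)c2)c(OC)c1 | intermediate
17 | (1R,2R)-2-(4-allyl-2,6-dimethoxyphenoxy)-1-(3,4,5-trimethoxyphenyl)propane-1,3-diol | C=CCc1cc(OC)c(O[C@H](CO)[C@H](O)c2cc(OC)c(OC)c(OC)c2)c(OC)c1 | target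

Total step count: 8. Longest linear sequence: 8 steps (1 to 17).

**Steps most likely to fail**

Step 3. The acid may discriminate the aldehyde faces poorly when the bulky 2,6-dimethoxyphenoxy group sits axial in the chair, or acid-promoted Z to E isomerisation of the enol ether may leak anti product. The fallback moves absolute control from the catalyst onto boron (Brown-type (Z)-γ-alkoxyallylboration). It sets out from 3 and comes back at 10.
- Lithium species 5 is made as in step 2 and trapped at −78 °C with (−)-B-methoxydiisopinocampheylborane (the enantiomer derived from (+)-α-pinene) to give lithium [(Z)-3-(2,6-dimethoxyphenoxy)allyl]bis(isopinocampheyl)(methoxy)borate F1.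
- BF3·OEt2 abstracts methoxide and leaves [(Z)-3-(2,6-dimethoxyphenoxy)allyl]diisopinocampheylborane F2.
- F2 is treated in the same flask with 8 at −78 °C and should give, through the same chair, [(1R,2R)-2-(2,6-dimethoxyphenoxy)-1-(3,4,5-trimethoxyphenyl)but-3-en-1-yl] diisopinocampheylborinate F3.
- NaOH/H2O2 work-up releases 10, and the route continues at step 4.

Step 2. sec-BuLi may metalate a ring carbon beside a methoxy group, or attack the allyl terminus with expulsion of the phenoxide, instead of removing the allylic proton; the enol ether boronate may also decompose on isolation. The fallback makes the same C7–C8 bond with the same syn sense by an Evans boron aldol, without any allyl anion. It sets out from 1 and comes back at 13, replacing steps 2 to 4.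
- Alkylation of 1 with bromoacetic acid (aq. NaOH, reflux, then acidification) gives (2,6-dimethoxyphenoxy)acetic acid F4.
- Dicyclohexylcarbodiimide/DMAP coupling with (S)-4-benzyloxazolidin-2-one gives (S)-4-benzyl-3-[(2,6-dimethoxyphenoxy)acetyl]oxazolidin-2-one F5.
- Bu2BOTf and i-Pr2NEt (CH2Cl2, −78 °C) give the (Z)-dibutylboron enolate F6, which adds 8 through a chair to give the dibutylboron aldolate F7.
- Buffered H2O2 work-up gives (S)-4-benzyl-3-[(2S,3R)-2-(2,6-dimethoxyphenoxy)-3-hydroxy-3-(3,4,5-trimethoxyphenyl)propanoyl]oxazolidin-2-one F8.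
- LiBH4 (THF, one equivalent of water, 0 °C) removes the auxiliary reductively and delivers 13.

Step 7. Transmetalation of the electron-rich aryl boronate to the π-allylpalladium may be slow, so that protodeboronation or palladium hydride migration of the new double bond into conjugation with ring B takes over. The fallback exchanges the roles of the partners (aryl electrophile, allyl nucleophile). It sets out from 15 and comes back at 16.
- Ipso-iododeboronation with NaI and sodium N-chloro-4-methylbenzenesulfonamide (THF/H2O, rt) gives (1R,2R)-1,3-bis(tert-butyldimethylsilyloxy)-2-(4-iodo-2,6-dimethoxyphenoxy)-1-(3,4,5-trimethoxyphenyl)propane F9.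
- Stille coupling with allyltributylstannane and Pd(PPh3)4 (toluene, 100 °C) gives 16.

**Further compounds**
F1 | step 3 | lithium [(Z)-3-(2,6-dimethoxyphenoxy)allyl]bis(isopinocampheyl)(methoxy)borate | [Li+].COc1cccc(OC)c1O/C=C\C[B-](OC)([C@@H]1C[C@@H]2C[C@H]([C@H]1C)C2(C)C)[C@@H]1C[C@@H]2C[C@H]([C@H]1C)C2(C)C
F2 | step 3 | [(Z)-3-(2,6-dimethoxyphenoxy)allyl]diisopinocampheylborane | COc1cccc(OC)c1O/C=C\CB([C@@H]1C[C@@H]2C[C@H]([C@H]1C)C2(C)C)[C@@H]1C[C@@H]2C[C@H]([C@H]1C)C2(C)C
F3 | step 3 | [(1R,2R)-2-(2,6-dimethoxyphenoxy)-1-(3,4,5-trimethoxyphenyl)but-3-en-1-yl] diisopinocampheylborinate | COc1cccc(OC)c1O[C@H](C=C)[C@H](OB([C@@H]1C[C@@H]2C[C@H]([C@H]1C)C2(C)C)[C@@H]1C[C@@H]2C[C@H]([C@H]1C)C2(C)C)c1cc(OC)c(OC)c(OC)c1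
F4 | step 2 | (2,6-dimethoxyphenoxy)acetic acid | COc1cccc(OC)c1OCC(=O)O
F5 | step 2 | (S)-4-benzyl-3-[(2,6-dimethoxyphenoxy)acetyl]oxazolidin-2-one | COc1cccc(OC)c1OCC(=O)N1[C@@H](Cc2ccccc2)COC1=O
F6 | step 2 | (Z)-dibutylboron enolate of F5 | CCCCB(CCCC)O/C(=C\Oc1c(OC)cccc1OC)N1[C@@H](Cc2ccccc2)COC1=O
F7 | step 2 | dibutylboron aldolate of F8 | COc1cccc(OC)c1O[C@H](C(=O)N1[C@@H](Cc2ccccc2)COC1=O)[C@H](OB(CCCC)CCCC)c1cc(OC)c(OC)c(OC)c1
F8 | step 2 | (S)-4-benzyl-3-[(2S,3R)-2-(2,6-dimethoxyphenoxy)-3-hydroxy-3-(3,4,5-trimethoxyphenyl)propanoyl]oxazolidin-2-one | COc1cccc(OC)c1O[C@H](C(=O)N1[C@@H](Cc2ccccc2)COC1=O)[C@H](O)c1cc(OC)c(OC)c(OC)c1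
F9 | step 7 | (1R,2R)-1,3-bis(tert-butyldimethylsilyloxy)-2-(4-iodo-2,6-dimethoxyphenoxy)-1-(3,4,5-trimethoxyphenyl)propane | COc1cc(I)cc(OC)c1O[C@H](CO[Si](C)(C)C(C)(C)C)[C@H](O[Si](C)(C)C(C)(C)C)c1cc(OC)c(OC)c(OC)c1
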